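**Retrosynthetic overview**
1. Ester C–O last: target ⇒ (−)-drimenol 11 + (E)-3,4-diacetoxycinnamic acid 12, then removal of the two acetates.
2. C9–H: 11 ⇒ spiro vinyl cyclic carbonate 10 by Pd/formate hydrogenolysis (hydride to C9 with inversion, Δ7 alkene kept).
3. Key C9–C11 bond: 10 ⇒ 11-nor enone 8 + LiCH2OLi, a hydroxymethyl-anion (d1, polarity-reversed) synthon added to the C9 carbonyl; both carbons are electrophilic in normal polarity.
4. Ring A (formed second): 8 ⇒ 6-allyl-6-methylcarvone 5 by cation–olefin closure of C3–C4 (the isopropenyl group becomes the gem-dimethyl C4), then C–Br removal.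
5. Ring B (present from the start) = (R)-carvone 1; quaternary C10 from α′-methylation, then allylation anti to the isopropenyl group.

Assumption: drimane numbering (C1–C15) is used for positions; LDA, n-BuLi, (tributylstannyl)methanol and (E)-3,4-diacetoxycinnamic acid are bought.

**Step 1**
Reactants: 1 (R)-(−)-carvone
Product: 3 6-methylcarvone [(5R)-2,6-dimethyl-5-(prop-1-en-2-yl)cyclohex-2-en-1-one; C6 epimers], via lithium enolate 2 (not isolated)
Conditions: LDA (1.1 equiv), THF, −78 °C; then MeI, −78 → 0 °C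
Reagents that add atoms: iodomethane, CI
Why: Kinetic α′-deprotonation of the enone followed by enolate C-alkylation installs the future C10 methyl; the new centre is re-enolised in step 2, so its configuration does not matter.

**Step 2**
Reactants: 3 6-methylcarvone
Product: 5 (5S,6S)-2,6-dimethyl-6-(prop-2-en-1-yl)-5-(prop-1-en-2-yl)cyclohex-2-en-1-one (allyl trans to isopropenyl), via lithium enolate 4 (not isolated)
Conditions: LDA (1.2 equiv), THF, −78 → −20 °C; then allyl bromide, DMPU, −78 °C → rt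
Reagents that add atoms: allyl bromide, C=CCBr
Why: Enolate alkylation in which allyl bromide attacks the trisubstituted enolate anti to the neighbouring isopropenyl group, so the allyl chain (C1–C3) ends trans and the methyl cis to it, which sets the quaternary C10 as needed for a trans-decalin with axial methyl.

**Step 3**
Reactants: 5 (5S,6S)-6-allyl-6-methylcarvone
Product: 7 (4aS,8aS)-7-bromo-2,5,5,8a-tetramethyl-4a,5,6,7,8,8a-hexahydronaphthalen-1(4H)-one (C–Br epimers), via tertiary bromide 6 (not isolated)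
Conditions: anhydrous HBr (1.05 equiv), CH2Cl2, −40 °C; then ZnBr2 (20 mol %), −40 → 0 °C
Reagents that add atoms: hydrogen bromide, Br
Why: Markovnikov hydrobromination of the isopropenyl group and ZnBr2 ionisation give the tertiary C4 cation, which adds 6-endo to the terminal alkene (intramolecular Lewis-acid-catalysed tert-alkyl halide–alkene addition, a cation–olefin cyclisation) with bromide capture at C2; the two tethers are trans-diequatorial, so ring A closes trans-fused and C4 becomes gem-dimethyl.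

**Step 4**
Reactants: 7 bromo enone
Product: 8 (4aS,8aS)-2,5,5,8a-tetramethyl-4a,5,6,7,8,8a-hexahydronaphthalen-1(4H)-one (11-nor-drim-7-en-9-one)
Conditions: n-Bu3SnH, AIBN (cat.), PhH, 80 °C
Reagents that add atoms: none
Why: Radical chain dehalogenation (tin hydride reduction) removes the secondary bromide without touching the enone or any stereocentre.

**Step 5 (key step)**
Reactants: 8 11-nor-drim-7-en-9-one
Product: 10 (4S,4a′S,8a′S)-2′,5′,5′,8a′-tetramethyl-4a′,5′,6′,7′,8′,8a′-hexahydro-4′H-spiro[1,3-dioxolane-4,1′-naphthalen]-2-one (O9 on the β face; C11 on the α face), via dilithium dialkoxide 9 (not isolated)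
Conditions: Bu3SnCH2OH, n-BuLi (2 equiv per Sn), THF, −78 → 0 °C; add 8, −78 → 0 °C; then ClCO2Me, −78 °C → rt
Reagents that add atoms: (tributylstannyl)methanol, CCCC[Sn](CCCC)(CCCC)CO; methyl chloroformate, COC(=O)Cl
Why: Seebach's lithiomethanolate, an α-oxygenated carbanion made by Sn–Li exchange (hydroxymethyl-anion d1 synthon), adds 1,2 to the C9 carbonyl from the α face (axial attack anti to the axial C10 methyl), joining two natively electrophilic carbons; the chloroformate quench (O-acylation, then intramolecular transesterification) closes the cyclic carbonate.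

**Step 6**
Reactants: 10 spiro vinyl cyclic carbonate
Product: 11 (−)-drimenol, [(1S,4aS,8aS)-2,5,5,8a-tetramethyl-1,4,4a,5,6,7,8,8a-octahydronaphthalen-1-yl]methanol
Conditions: Pd2(dba)3·CHCl3 (2.5 mol %), n-Bu3P (10 mol %), HCO2H, Et3N, dioxane, 70 °C
Reagents that add atoms: none
Why: Tsuji–Shimizu Pd-catalysed formate hydrogenolysis of an alkenyl cyclic carbonate, in which Pd(0) ionises the β C9–O bond from the α face, CO2 is lost and the Pd hydride is delivered to the more substituted allyl terminus C9 on the α face (net inversion), giving 9α-H, 9β-CH2OH and the Δ7 alkene.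

**Step 7**
Reactants: 11 (−)-drimenol; 12 (E)-3,4-diacetoxycinnamic acid
Product: 13 drimenyl (E)-3,4-diacetoxycinnamate
Conditions: DCC, DMAP (cat.), CH2Cl2, 0 °C → rt
Reagents that add atoms: none
Why: Steglich esterification of the primary alcohol; no stereocentre is involved and the (E)-alkene is carried over from 12.

**Step 8**
Reactants: 13 drimenyl (E)-3,4-diacetoxycinnamate
Product: 14 drimenyl (E)-caffeate (target)
Conditions: K2CO3 (0.3 equiv), MeOH/CH2Cl2, 0 °C, argon; AcOH quench
Reagents that add atoms: none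
Why: Zemplén-type transesterification cleaves the two aryl acetates, which are far more electrophilic than the hindered alkyl cinnamate, and frees the catechol.

**Compound list**
1 | (R)-(−)-carvone | CC1=CC[C@H](CC1=O)C(C)=C | starting material
2 | lithium dienolate of 1 | CC1=CC[C@H](C=C1O[Li])C(C)=C | intermediate
3 | (5R)-2,6-dimethyl-5-(prop-1-en-2-yl)cyclohex-2-en-1-one (6-methylcarvone, C6 epimers) | CC1=CC[C@H](C(C)C1=O)C(C)=C | intermediate
4 | lithium dienolate of 3 | CC1=CC[C@H](C(C)=C1O[Li])C(C)=C | intermediate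
5 | (5S,6S)-2,6-dimethyl-6-(prop-2-en-1-yl)-5-(prop-1-en-2-yl)cyclohex-2-en-1-one | CC1=CC[C@@H](C(C)=C)[C@](C)(CC=C)C1=O | intermediate
6 | (5R,6S)-5-(2-bromopropan-2-yl)-2,6-dimethyl-6-(prop-2-en-1-yl)cyclohex-2-en-1-one | CC1=CC[C@@H](C(C)(C)Br)[C@](C)(CC=C)C1=O | intermediate
7 | (4aS,8aS)-7-bromo-2,5,5,8a-tetramethyl-4a,5,6,7,8,8a-hexahydronaphthalen-1(4H)-one (C7 epimers) | CC1=CC[C@H]2C(C)(C)CC(Br)C[C@]2(C)C1=O | intermediate
8 | (4aS,8aS)-2,5,5,8a-tetramethyl-4a,5,6,7,8,8a-hexahydronaphthalen-1(4H)-one | CC1=CC[C@H]2C(C)(C)CCC[C@]2(C)C1=O | intermediate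
9 | dilithium (1S,4aS,8aS)-2,5,5,8a-tetramethyl-1-(oxidomethyl)-1,4,4a,5,6,7,8,8a-octahydronaphthalen-1-olate | CC1=CC[C@H]2C(C)(C)CCC[C@]2(C)[C@]1(O[Li])CO[Li] | intermediate
10 | (4S,4a′S,8a′S)-2′,5′,5′,8a′-tetramethyl-4a′,5′,6′,7′,8′,8a′-hexahydro-4′H-spiro[1,3-dioxolane-4,1′-naphthalen]-2-one | CC1=CC[C@H]2C(C)(C)CCC[C@]2(C)[C@]13COC(=O)O3 | intermediate
11 | (−)-drimenol | CC1=CC[C@H]2C(C)(C)CCC[C@]2(C)[C@H]1CO | intermediate
12 | (E)-3,4-diacetoxycinnamic acid | CC(=O)Oc1ccc(/C=C/C(=O)O)cc1OC(C)=O | starting material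
13 | drimenyl (E)-3,4-diacetoxycinnamate | CC1=CC[C@H]2C(C)(C)CCC[C@]2(C)[C@H]1COC(=O)/C=C/c1ccc(OC(C)=O)c(OC(C)=O)c1 | intermediate
14 | drimenyl (E)-caffeate | CC1=CC[C@H]2C(C)(C)CCC[C@]2(C)[C@H]1COC(=O)/C=C/c1ccc(O)c(O)c1 | target

**Totals**
Total step count: 8. Longest linear sequence: 8 (1 → 14).

**Three steps most likely to fail**

Step 3. The closure passes through a secondary cation at C2, so it may be slow and lose out to E1 elimination or hydride/methyl shifts. The fallback sets out from 3 and comes back at 8. Alkylate 3 with (E)-(3-bromoprop-1-en-1-yl)trimethylsilane (LDA, THF/DMPU) to give the vinylsilane (5S,6S)-2,6-dimethyl-5-(prop-1-en-2-yl)-6-[(2E)-3-(trimethylsilyl)prop-2-en-1-yl]cyclohex-2-en-1-one F1. The same HBr/ZnBr2 treatment then ends by ipso attack on the vinylsilane (β-silyl cation, loss of Me3SiBr) and gives the ring-A alkene (4aS,8aS)-2,5,5,8a-tetramethyl-4a,5,8,8a-tetrahydronaphthalen-1(4H)-one F2, with no secondary cation and no tin step. Diimide (2-nitrobenzenesulfonyl hydrazide, Et3N) reduces only the disubstituted ring-A double bond and gives 8.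

Step 5. The dianion reagent is strongly basic, the ketone is flanked by a quaternary carbon, and γ-deprotonation or poor conversion is possible. The fallback sets out from 8 and comes back at 11. Dimethylsulfonium methylide (Me3S+ I−, n-BuLi, THF, −10 °C; Corey–Chaykovsky) adds from the same α face and gives the spiro vinyl epoxide (2S,4a′S,8a′S)-2′,5′,5′,8a′-tetramethyl-4a′,5′,6′,7′,8′,8a′-hexahydro-4′H-spiro[oxirane-2,1′-naphthalene] F3. Under the Pd/n-Bu3P/HCO2H–Et3N conditions of step 6 (alkenyloxirane hydrogenolysis with inversion) F3 gives 11 directly.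

Step 6. Ionisation of the hindered tertiary allylic C–O bond may be slow, and hydride could go to C7 (giving drim-8-en-11-ol) or a diene could form by β-hydride elimination. The fallback sets out from 10 and comes back at 11. LiAlH4 (THF, 0 °C) opens the carbonate to the diol (1S,4aS,8aS)-1-(hydroxymethyl)-2,5,5,8a-tetramethyl-1,4,4a,5,6,7,8,8a-octahydronaphthalen-1-ol F4. 1,1′-Thiocarbonyldiimidazole converts it into the cyclic thionocarbonate (4S,4a′S,8a′S)-2′,5′,5′,8a′-tetramethyl-4a′,5′,6′,7′,8′,8a′-hexahydro-4′H-spiro[1,3-dioxolane-4,1′-naphthalene]-2-thione F5. Corey–Winter olefination (P(OMe)3, 110 °C) gives the exocyclic diene (4aS,8aS)-2,5,5,8a-tetramethyl-1-methylidene-1,4,4a,5,6,7,8,8a-octahydronaphthalene F6. 9-BBN followed by H2O2/NaOH hydroborates the 1,1-disubstituted C9=C11 bond from the α face (anti to the C10 methyl) and gives 11.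

**Further compounds**
F1 | step 3 | (5S,6S)-2,6-dimethyl-5-(prop-1-en-2-yl)-6-[(2E)-3-(trimethylsilyl)prop-2-en-1-yl]cyclohex-2-en-1-one | CC1=CC[C@@H](C(C)=C)[C@](C)(C/C=C/[Si](C)(C)C)C1=O
F2 | step 3 | (4aS,8aS)-2,5,5,8a-tetramethyl-4a,5,8,8a-tetrahydronaphthalen-1(4H)-one | CC1=CC[C@H]2C(C)(C)C=CC[C@]2(C)C1=O
F3 | step 5 | (2S,4a′S,8a′S)-2′,5′,5′,8a′-tetramethyl-4a′,5′,6′,7′,8′,8a′-hexahydro-4′H-spiro[oxirane-2,1′-naphthalene] | CC1=CC[C@H]2C(C)(C)CCC[C@]2(C)[C@]13CO3
F4 | step 6 | (1S,4aS,8aS)-1-(hydroxymethyl)-2,5,5,8a-tetramethyl-1,4,4a,5,6,7,8,8a-octahydronaphthalen-1-ol | CC1=CC[C@H]2C(C)(C)CCC[C@]2(C)[C@]1(O)CO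
F5 | step 6 | (4S,4a′S,8a′S)-2′,5′,5′,8a′-tetramethyl-4a′,5′,6′,7′,8′,8a′-hexahydro-4′H-spiro[1,3-dioxolane-4,1′-naphthalene]-2-thione | CC1=CC[C@H]2C(C)(C)CCC[C@]2(C)[C@]13COC(=S)O3
F6 | step 6 | (4aS,8aS)-2,5,5,8a-tetramethyl-1-methylidene-1,4,4a,5,6,7,8,8a-octahydronaphthalene | CC1=CC[C@H]2C(C)(C)CCC[C@]2(C)C1=C
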